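**Retrosynthetic overview**
1. Target 14 ← global O-demethylation of pentamethyl ether 13 ← C3 hydroxylation (epoxidation, acid opening) of flavone 11 ← 7-O-methylation of flavone 10.
2. Key disconnection: ring C of 10 is cut at C4–C4a and O1–C2, giving benzylresorcinol 6 and aroylacetate 7 (thermal Mentzer annulation). Ring C is the only ring formed; rings A, B and the benzyl ring arrive intact.
3. Feature used: in ring A the benzylated carbon C8 lies between C8a–O1 and C7–OH, with the C5 oxygen para to it. In 6 this is a mirror plane through the benzyl carbon and C–OMe, so the two free CH carbons (future C4a or C6) are identical, and the only free hydroxyl beside either one also flanks the benzyl carbon. Annulation can therefore give only the 8-benzyl chromone.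
4. 6 ← MOM removal ← lithiation of bis-MOM ether 2 between its two MOM ethers and benzylation with 3 ← 5-methoxyresorcinol 1.

Key step: step 4

Remark on the chemistry: the target has no stereogenic element, so no enantiocontrol is needed. The only stereogenic intermediate (flavone epoxide 12) is racemic and loses both centres within the same step.

**Route**

Step 1
Reactants: 1 5-methoxybenzene-1,3-diol (5-methoxyresorcinol)
Product: 2 1-methoxy-3,5-bis(methoxymethoxy)benzene
Conditions: NaH (2.4 equiv), MOMCl (2.4 equiv), DMF, 0 °C → rt
Reagents that add atoms: chloromethyl methyl ether, COCCl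
Why: Williamson-type O-alkylation of the bis-phenoxide with the reactive α-chloro ether should give the bis-acetal, which later serves as the directing group for metalation.

Step 2
Reactants: 2 1-methoxy-3,5-bis(methoxymethoxy)benzene; 3 1-(bromomethyl)-4-methoxybenzene (4-methoxybenzyl bromide)
Product: 5 5-methoxy-2-(4-methoxybenzyl)-1,3-bis(methoxymethoxy)benzene, via aryllithium 4 (not isolated)
Conditions: n-BuLi (0.95 equiv), THF, 0 °C → rt, 1 h; then CuI (10 mol%), 3, −78 °C → rt
Reagents that add atoms: none
Why: Directed ortho-metalation should occur at the ring carbon flanked by the two MOM ethers, the stronger chelating directors (the slight excess of 2 lets the aryllithiums equilibrate to the doubly chelated 4), and copper-catalysed SN2 displacement of the benzylic bromide then forms the diarylmethane bond.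

Step 3
Reactants: 5 5-methoxy-2-(4-methoxybenzyl)-1,3-bis(methoxymethoxy)benzene
Product: 6 5-methoxy-2-(4-methoxybenzyl)benzene-1,3-diol
Conditions: 3 M HCl, MeOH, 50 °C
Reagents that add atoms: none
Why: Acid-catalysed acetal cleavage should free both phenols, with methanol trapping the formaldehyde equivalent as its dimethyl acetal so that it cannot alkylate the electron-rich ring.

Step 4
Reactants: 6 5-methoxy-2-(4-methoxybenzyl)benzene-1,3-diol; 7 ethyl 3-(3,4-dimethoxyphenyl)-3-oxopropanoate
Product: 10 7-hydroxy-5-methoxy-2-(3,4-dimethoxyphenyl)-8-(4-methoxybenzyl)-4H-chromen-4-one, via aroylketene 8 (not isolated), via beta-diketone 9 (not isolated)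
Conditions: 7 (1.5 equiv), neat melt, 240–250 °C, N2 stream (EtOH and H2O swept out), 2 h
Reagents that add atoms: none
Why: On heating, 7 should lose ethanol to give aroylketene 8, whose ketene carbon is attacked by one of the two equivalent free ring carbons of 6 (directly, or through the aryl ester and a thermal acyl shift), giving o-hydroxyaryl β-diketone 9 and the C4–C4a bond. The hydroxyl beside the new acyl group then adds to the aroyl carbonyl in a 6-exo-trig closure and water is lost, forming O1–C2 and the pyranone ring C. The closest known reaction is the Mentzer thermal chromone synthesis from phloroglucinol-type phenols and aroylacetates, which gives 5,7-dioxygenated flavones. No stereocenter is formed. Chromone must form in preference to the Pechmann coumarin, and the acid-free melt is chosen so that the ring carbon attacks the ketene (ester) carbon and not an acid-activated ketone. The 8-benzyl regiochemistry follows from the mirror plane of 6, which makes both acylation sites identical, and from the methyl ether on the other ortho oxygen, which leaves only the hydroxyl next to the benzyl carbon able to close; a second annulation at C6/7-OH should be slowed by the deactivating pyranone carbonyl.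

Step 5
Reactants: 10 7-hydroxy-5-methoxy-2-(3,4-dimethoxyphenyl)-8-(4-methoxybenzyl)-4H-chromen-4-one
Product: 11 5,7-dimethoxy-2-(3,4-dimethoxyphenyl)-8-(4-methoxybenzyl)-4H-chromen-4-one
Conditions: MeI, K2CO3, acetone, reflux
Reagents that add atoms: iodomethane, CI
Why: Williamson etherification of the acidic 7-hydroxyl (vinylogous to the C4 carbonyl) should be clean and removes the only free phenol before the oxidation step.

Step 6
Reactants: 11 5,7-dimethoxy-2-(3,4-dimethoxyphenyl)-8-(4-methoxybenzyl)-4H-chromen-4-one
Product: 13 3-hydroxy-5,7-dimethoxy-2-(3,4-dimethoxyphenyl)-8-(4-methoxybenzyl)-4H-chromen-4-one, via flavone epoxide 12 (not isolated)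
Conditions: DMDO (ca. 0.08 M in acetone, 3–5 equiv), CH2Cl2, 0 °C → rt, dark; evaporate; then p-TsOH·H2O (cat.), CH2Cl2, rt
Reagents that add atoms: dimethyldioxirane, CC1(C)OO1
Why: Dioxirane epoxidation of the C2=C3 enol-ether double bond of the flavone, followed by acid-catalysed opening at C2 (cation stabilised by O1 and the aryl group) and loss of H3, is the established flavone-to-flavonol conversion; the transient cis-fused racemic epoxide loses both stereocenters on aromatisation.

Step 7
Reactants: 13 3-hydroxy-5,7-dimethoxy-2-(3,4-dimethoxyphenyl)-8-(4-methoxybenzyl)-4H-chromen-4-one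
Product: 14 8-p-hydroxybenzylquercetin, 2-(3,4-dihydroxyphenyl)-3,5,7-trihydroxy-8-(4-hydroxybenzyl)-4H-chromen-4-one
Conditions: BBr3 (1 M in CH2Cl2, 10 equiv), CH2Cl2, −78 °C → rt; then ice/H2O
Reagents that add atoms: none
Why: Lewis-acid cleavage of all five aryl methyl ethers with boron tribromide at or below room temperature should leave the diarylmethane C–C bonds intact and avoids the hot protic acid that would invite Wessely–Moser isomerisation of the 8-benzyl group to C6.

**Compound list**
1 | 5-methoxybenzene-1,3-diol (5-methoxyresorcinol) | COc1cc(O)cc(O)c1 | starting material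
2 | 1-methoxy-3,5-bis(methoxymethoxy)benzene | COCOc1cc(OC)cc(OCOC)c1 | intermediate
3 | 1-(bromomethyl)-4-methoxybenzene (4-methoxybenzyl bromide) | COc1ccc(CBr)cc1 | starting material
4 | [4-methoxy-2,6-bis(methoxymethoxy)phenyl]lithium (formed in situ) | [Li]c1c(OCOC)cc(OC)cc1OCOC | intermediate
5 | 5-methoxy-2-(4-methoxybenzyl)-1,3-bis(methoxymethoxy)benzene | COCOc1cc(OC)cc(OCOC)c1Cc1ccc(OC)cc1 | intermediate
6 | 5-methoxy-2-(4-methoxybenzyl)benzene-1,3-diol | COc1cc(O)c(Cc2ccc(OC)cc2)c(O)c1 | intermediate
7 | ethyl 3-(3,4-dimethoxyphenyl)-3-oxopropanoate | CCOC(=O)CC(=O)c1ccc(OC)c(OC)c1 | starting material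
8 | 3-(3,4-dimethoxyphenyl)-3-oxoprop-1-en-1-one (aroylketene, formed in situ) | O=C=CC(=O)c1ccc(OC)c(OC)c1 | intermediate
9 | 1-[2,4-dihydroxy-6-methoxy-3-(4-methoxybenzyl)phenyl]-3-(3,4-dimethoxyphenyl)propane-1,3-dione (formed in situ) | COc1ccc(Cc2c(O)cc(OC)c(C(=O)CC(=O)c3ccc(OC)c(OC)c3)c2O)cc1 | intermediate
10 | 7-hydroxy-5-methoxy-2-(3,4-dimethoxyphenyl)-8-(4-methoxybenzyl)-4H-chromen-4-one | COc1ccc(Cc2c(O)cc(OC)c3c(=O)cc(-c4ccc(OC)c(OC)c4)oc23)cc1 | intermediate
11 | 5,7-dimethoxy-2-(3,4-dimethoxyphenyl)-8-(4-methoxybenzyl)-4H-chromen-4-one | COc1ccc(Cc2c(OC)cc(OC)c3c(=O)cc(-c4ccc(OC)c(OC)c4)oc23)cc1 | intermediate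
12 | rac-2,3-epoxy-5,7-dimethoxy-2-(3,4-dimethoxyphenyl)-8-(4-methoxybenzyl)-2,3-dihydro-4H-chromen-4-one (flavone 2,3-epoxide, cis-fused by necessity, racemic, one enantiomer drawn, formed in situ) | O=C1c2c(OC)cc(OC)c(Cc3ccc(OC)cc3)c2O[C@]2(c3ccc(OC)c(OC)c3)O[C@H]12 | intermediate
13 | 3-hydroxy-5,7-dimethoxy-2-(3,4-dimethoxyphenyl)-8-(4-methoxybenzyl)-4H-chromen-4-one | COc1ccc(Cc2c(OC)cc(OC)c3c(=O)c(O)c(-c4ccc(OC)c(OC)c4)oc23)cc1 | intermediate
14 | 8-p-hydroxybenzylquercetin | O=c1c(O)c(-c2ccc(O)c(O)c2)oc2c(Cc3ccc(O)cc3)c(O)cc(O)c12 | target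

**Step count**
Total: 7 steps. Longest linear sequence: 7 steps (1 → 14); compounds 3 and 7 enter as purchased materials.

**Steps most likely to fail, with fallbacks**

Step 4 (key annulation). The melt may divert to Pechmann-type closure giving the 4-arylcoumarin, stop at O-acylation without acyl transfer to carbon, or degrade the electron-rich phenol before acylation. Fallback, from 6 back to 10: ring C would be built stepwise. C-acetylation of 6 with acetic anhydride and BF3·OEt2, again at either of the two equivalent ring carbons, would give 1-[2,4-dihydroxy-6-methoxy-3-(4-methoxybenzyl)phenyl]ethan-1-one F1. Claisen–Schmidt condensation of this ketone with 3,4-dimethoxybenzaldehyde (KOH, EtOH, rt) would give (E)-1-[2,4-dihydroxy-6-methoxy-3-(4-methoxybenzyl)phenyl]-3-(3,4-dimethoxyphenyl)prop-2-en-1-one F2. Oxidative cyclisation with catalytic I2 in DMSO at 120–130 °C, through the only hydroxyl ortho to the enone, would then deliver 10.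

Step 6 (C3 hydroxylation). The dioxirane may oxidise the doubly benzylic CH2 or the electron-rich anisole rings in competition with the slow epoxidation of the electron-poor C2=C3 bond, and the labile 5,7-dialkoxy epoxide may decompose before rearrangement. Fallback, from 11 back to 13: deprotonation at C3 with LDA in THF at −78 °C would give 5,7-dimethoxy-2-(3,4-dimethoxyphenyl)-3-lithio-8-(4-methoxybenzyl)-4H-chromen-4-one F3. Trapping with trimethyl borate would give dimethyl [5,7-dimethoxy-2-(3,4-dimethoxyphenyl)-8-(4-methoxybenzyl)-4-oxo-4H-chromen-3-yl]boronate F4, and oxidation with AcOH/H2O2 would convert the C–B bond into the C3–OH of 13 without any electrophilic oxygen-transfer reagent.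

Step 2 (metalation and benzylation). The benzylic bromide may be consumed by halogen–lithium exchange and Wurtz-type homocoupling, returning protonated 2, and some metalation may leak to the positions flanked by OMe and OMOM. Fallback, from aryllithium 4 (generated from 2 as in step 2) back to 6: the C–C bond would be made by carbonyl addition instead of displacement. Addition of 4 to 4-methoxybenzaldehyde would give racemic [4-methoxy-2,6-bis(methoxymethoxy)phenyl](4-methoxyphenyl)methanol F5, a stage at which regioisomeric carbinols could be removed by chromatography. Ionic hydrogenation with Et3SiH/TFA in CH2Cl2 (0 °C → rt) would reduce the doubly stabilised benzhydryl cation to the methylene and strip both MOM groups in the same pot, the silane reducing the released methoxymethyl cations, so that 6 is reached directly.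

**Further compounds**
F1 | step 4 | 1-[2,4-dihydroxy-6-methoxy-3-(4-methoxybenzyl)phenyl]ethan-1-one | CC(=O)c1c(O)c(Cc2ccc(OC)cc2)c(O)cc1OC
F2 | step 4 | (E)-1-[2,4-dihydroxy-6-methoxy-3-(4-methoxybenzyl)phenyl]-3-(3,4-dimethoxyphenyl)prop-2-en-1-one | COc1ccc(Cc2c(O)cc(OC)c(C(=O)/C=C/c3ccc(OC)c(OC)c3)c2O)cc1
F3 | step 6 | 5,7-dimethoxy-2-(3,4-dimethoxyphenyl)-3-lithio-8-(4-methoxybenzyl)-4H-chromen-4-one | [Li]c1c(-c2ccc(OC)c(OC)c2)oc2c(Cc3ccc(OC)cc3)c(OC)cc(OC)c2c1=O
F4 | step 6 | dimethyl [5,7-dimethoxy-2-(3,4-dimethoxyphenyl)-8-(4-methoxybenzyl)-4-oxo-4H-chromen-3-yl]boronate | COB(OC)c1c(-c2ccc(OC)c(OC)c2)oc2c(Cc3ccc(OC)cc3)c(OC)cc(OC)c2c1=O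
F5 | step 2 | [4-methoxy-2,6-bis(methoxymethoxy)phenyl](4-methoxyphenyl)methanol (racemic) | COCOc1cc(OC)cc(OCOC)c1C(O)c1ccc(OC)cc1
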